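Late on, at 6.00 min, the spring run reads 99 % of the starting material as product and the midnight run 102 %. The end of each curve therefore shows the charge of the limiting reagent, the starting material, converted, and says nothing of speed. The charge of free catalyst shows earlier: at 1.33 min the spring and midnight runs read 64 % and 74 %.

common to all: starting material 0.050 M; gas 3.2 mM (held)
- spring: free catalyst 0.60 mM; run made earlier
- midnight: free catalyst 0.95 mM; run made earlier
- flask: free catalyst 0.43 mM

| run | time / min | product / % |
|---|---|---|
| spring | 0.417 | 21 |
| spring | 1.33 | 64 |
| spring | 2.00 | 91 |
| spring | 3.00 | 101 |
| spring | 5.00 | 99 |
| spring | 6.00 | 99 |
| midnight | 0.417 | 23 |
| midnight | 1.33 | 74 |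
| midnight | 2.00 | 102 |
| midnight | 3.00 | 100 |
| midnight | 5.00 | 101 |
| midnight | 6.00 | 102 |

(each reading ± 1.5 percentage points)

- apparent order in free catalyst when 30 % of the starting material are converted (percent change of the rate of making product for one percent more free catalyst charged)
- factor on the rate of making product when 30 % of the starting material are converted if free catalyst is charged twice over

- the analysis behind the earlier runs scatters by 1.5 percentage points, standard deviation
- at the start none of the gas is in solution

Turned round, the question is what would put the flask's order above one half, the even case. Take two resistances in series, one falling with free catalyst and one indifferent to it. The order is then the first resistance's share, and the balance charge, the free catalyst charge at which the two shares are equal, comes from those two readings, taken as average rates, as 0.348 mM. In that law an order above one half needs a charge below balance. The flask stands above it, at 1.24 of balance, which gives my reckoning an order of 0.447 and a doubling factor of 1.29. The margin is thin: moving each reading one standard deviation apart lifts balance to 0.526 mM, and the flask then stands below it.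

The forecast assumes “gas transfer in series with catalytic consumption”, the same law as my reckoning, so its like numbers are no check. It gives an order of 0.45 (0.25 to 0.68) and a doubling factor of 1.29 (1.15 to 1.52).

The flask gives an order of 0.54 and a factor of 1.35.

    coupling partner + free catalyst → catalyst intermediate A (k = 736 /M/s)
    starting material + catalyst intermediate A → catalyst intermediate B (k = 142 /M/s)
    gas ⇌ coupling partner, rate k3*(csat - [coupling partner]) (kL = 0.210 /s)
    catalyst intermediate C → free catalyst + product (k = 248 /s)
    catalyst intermediate B → released group + catalyst intermediate C (k = 10.7 /s)

That order lies above one half, so on the balance scale the flask stands at 0.852 of balance, on the other side from my reckoning. At 0.500 min the flask holds 77.1 % of its catalyst free, 14.8 % as catalyst intermediate A, 7.82 % as catalyst intermediate B and 0.338 % as catalyst intermediate C. Carried to free catalyst charged twice over, the balance charge of 0.348 mM puts the time to 30 % conversion at 0.777 of the flask's, and that second flask gives 0.745.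

(All runs were generated by integration for an exercise; scatter was added.)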